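All runs were computed from invented constants; the scatter is artificial.

| setting | midnight | dusk | flask |
|---|---|---|---|
| substrate | 13 mM | 30 mM | 20 mM |
| gas | 3.4 mM (held) | 3.4 mM (held) | 3.4 mM (held) |
| remark | run made earlier | run made earlier |  |
| time |  |  | 5.0 d |

- midnight (time / d: target / %, substrate / %): 0.333: 1.1, 97.8; 1.04: 4.5, 94.5; 1.67: 7.6, 92.1; 2.50: 11.3, 87.6; 4.00: 17.0, 81.5; 5.00: 20.9, 79.0
- dusk (time / d: target / %, substrate / %): 0.417: 0.9, 96.9; 0.625: 3.1, 96.2; 1.04: 4.9, 95.3; 1.67: 7.5, 90.9; 3.00: 12.6, 86.1; 5.00: 20.7, 78.6

(each reading ± 0.5 percentage points)

- at the start none of the gas is in solution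

- west: doubling the transfer coefficient of the gas, all else as stated
- east: doubling the saturation concentration of gas, all else as stated

* how much target there is at 5.0 d, in percent of the substrate charged
* the change that raises the amount of target at 5.0 d, in percent of the substrate charged most ("none" if none brings more than 2 percentage points) (west / east / none)
* amount of target at 5.0 d, in percent of the substrate charged, after west

At early times the two runs read alike: at 1.67 d the midnight run holds 7.6% target and the dusk run 7.5%, within the scatter of 0.5 percentage points, although dusk was charged 2.31 times as much substrate. So we treat each day's yield as a fixed share of the substrate still present.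

Substrate falls as the run goes on, so we take the yield as that share, times the time, times the mean substrate, which is the charge less half the yield. The yield then stands on both sides, and we go round. The two early readings average 7.55%, which gives a fractional rate of 0.0470 d⁻¹, the pseudo-first-order constant with the gas held.

For the flask at 5.0 d, a straight line gives 23.5%. Putting that back gives 20.7%, and a further round gives 21.1%. That is our answer, and the readings at 5.00 d, 20.9% and 20.7%, lie slightly lower.

If one gas goes into each target, dusk takes up 1.41 mM d⁻¹ and midnight 0.611 mM d⁻¹ at one fractional rate, so we expect west to add less than 2 points. These runs do not test east, but if the fractional rate follows dissolved gas, doubling it gives 36.0% after one round, so we choose east.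

The forecast says 20.8%, east as best and 21.1% after west: "Gas transfer is not limiting."

The flask gives 20.3%. East adds 14 points and west 0.17 points, so east is best, and after west the target stands at 20.5%.

    substrate ⇌ reactive form (K = 0.0170, k = 7.34 × 10⁻⁶ s⁻¹)
    partner + reactive form → target (k = 0.0102 L mol⁻¹ s⁻¹)
    gas ⇌ partner, rate k3*(csat - [partner]) (kL = 2.33 × 10⁻⁴ s⁻¹)

At 0.451 d the reactive form in this flask falls back 13 times faster than it goes on to target, and at 2.50 d partner stands at 98.8% of saturation. Read back through our rule, 20.3% gives this flask a fractional rate of 0.0452 d⁻¹. For the neighbour flask read at 3.0 d, our early 0.0470 d⁻¹ gives a straight line of 14.1%, and the same two rounds give 13.2%, while that neighbour holds 12.7%.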